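## Structural features

The target is pentacyclic. Its upper unit is a 2-phenyl-dihydropyran (O1, C2, C3, C4=C4a, C8a) fused through C4a–C8a to a non-aromatic carbocycle that carries a cross-conjugated C5 ketone and a C6=C7 vinylogous methyl ester. Its lower unit is a 2'',4''-trans flavan-4''-ol with methoxy groups on C7'' and C8''. The units are joined twice: by the C8–C6'' carbon–carbon bond and by the C8a–O–C5'' ether, which closes a dihydrofuran and makes C8a a ketal carbon (O1 and the furan oxygen) next to the tertiary benzylic methyl ether C8. C8 and C8a are contiguous, fully substituted stereocentres whose cis relation (C8–OMe cis to O1, C7 cis to C4a) is forced by the five-membered ring; C2 lies across O1 from C8a, and C2''/C4'' form a 1,3-pair. Fragile groups are the 4''-hydroxyl (benzylic to an arene with three oxygen donors, so it ionises and eliminates easily), the ketal C8a, and the dienone/vinylogous ester, a double Michael acceptor. The real difficulty is the C8/C8a pair: once the spiro centre exists, the C5 carbon on C4a lies almost eclipsed with C8 and screens the face of C8 to which C7 must be bonded, while the face next to O1 is open. The key step uses the fact that C8a carries both ring oxygens and is bonded to C8: an aryl 1,2-diketone with carbonyls at C8 and C8a, a C5'' phenol and a C2 hydroxyl can fold both oxygens onto C8a.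

## Logic of the disconnections

36 ⇒ 35. Only the O–Si bond at C4'' is cut. The 4''-hydroxyl is the most fragile group and stays masked to the end. The forward step needs a buffered fluoride source that spares the dienone and the ketal.

35 ⇒ 32. The C7–C8 bond and the O–CH3 bond on C8 are cut. An external carbon nucleophile would approach the C8 ketone of any spiro intermediate from the open face next to O1 and give the C8 epimer that cannot close the carbocycle. C7 is therefore tethered to C5 through C6 and delivered from inside. This removes the carbocycle and the C8 stereocentre in one move. The forward step must metalate the vinylic C7–H in the presence of the C8 ketone; the tether then fixes C7 cis to C4a and the oxygen cis to O1.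

32 ⇒ 31 ⇒ 28 + 29 ⇒ 27. The C7–OCH3 bond (conjugate addition of methanol), the C5–C6 bond (acyl–alkynyl) and the acid/ester change are cut. Placing the methoxy group on C7 by addition to an ynone avoids the regiochemical choice between O5 and O7 that O-methylation of a cyclic 1,3-dione would pose. Because the C8 ketone is the most electrophilic site, C5 can only be extended without free carbanions: acyl chloride, then palladium/copper coupling.

27 ⇒ 24 (key step). The O(C5'')–C8a and O1–C8a bonds are cut. Two rings and the C8a stereocentre disappear, leaving an open chain whose only stereocentres are C2, C2'' and C4''. The forward step needs reversible, weakly acidic conditions and acid-labile masks on both oxygens. The phenol mask is a design change: it keeps 20 from closing onto C8a and dehydrating to an alkylidene benzofuranone before the alkylidene is in place.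

24 ⇒ 20 + 23. The C4a=C4 bond is cut (Knoevenagel retron). This separates the chain that carries C2. The forward step needs amine-salt catalysis mild enough not to eliminate the β-silyloxy group of 23.

20 ⇒ 18 + 19. The C8a–C4a bond is cut (aldehyde/diazo ester homologation). The forward step needs hydride, not acyl, migration.

18 ⇒ 16 ⇒ 13 + 14. The aldehyde carbon is traced back to an alkene carbon (ozonolysis) and the C6''–C8 bond to an aryl anion and an acyl chloride. Oxidising an aryl methyl ketone with SeO2 in hot aqueous acid would endanger the acetal and the benzylic silyl ether; ozonolysis is neutral. C6'' is the only aryl C–H of that ring and lies between two oxygen donors, so metalation is unambiguous.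

13 ⇒ 12 ⇒ 11 ⇒ 10. The O–Si bond, the C4''–H bond and the acetal C–O bond are cut. The C4'' stereocentre is set by hydride delivery cis to phenyl. The acetal on O5'' later directs metalation and leaves together with the triethylsilyl group in the key step.

10 ⇒ 9 ⇒ 7 + 8. The O5''–CH3 bond (selective demethylation beside the C4'' carbonyl) and the C2''–phenyl bond are cut. C2'' is set by a chiral palladium catalyst.

7 ⇒ 4 + 5 and 4 ⇒ 1 + 2. The pyranone C2'' is cut back to a formamide acetal and the aryl–acyl bond to a Friedel–Crafts pair. In 1 the oxygen that becomes O1'' is the one flanked by a second methoxy group, so the 7'',8''-oxygenation is secured.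

23 ⇒ 22 ⇒ 21. Protection and partial reduction only; C2 comes from the chiral pool.

## Other disconnections considered

Alternative 1: The cut removes both carbon–phenyl bonds (C2–Ph and C2''–Ph) of the bis-flavanone A2 and leads to the biaryl bis-chromone A1, in which C8–C6'' already exists. The forward step would add phenylboronic acid to both enones with Pd(OCOCF3)2 and a chiral tert-butyl pyridine-oxazoline.
- In favour: it is the reaction used once in step 3, so precedent and catalyst control are equal. Doing it twice on one molecule should raise the enantiomeric purity statistically, which is better than the chosen plan. The C8–C6'' bond would come from an early cross-coupling instead of late aryl glyoxal chemistry, also better.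
- Against: A2 still has an aromatic upper ring and two flavanone carbonyls. The upper ring would have to be dearomatised oxidatively to set C8 and C8a, the upper C4 oxygen removed to give C4=C4a, and the lower carbonyl reduced trans-selectively in the presence of the upper one. The conjugate addition would also have to work beside a tetra-ortho-substituted biaryl axis.
- Comparison: the route to A2 is shorter and more convergent than the route to 27, but the hard stereocentres C8 and C8a remain open after its key step, whereas the chosen plan sets C8a under thermodynamic control.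

Alternative 2: The cut removes the C5''–O and C6''–C8 bonds and the methyl on the C8 oxygen. Forward, CsF would turn the o-silylaryl triflate A3 into the C5''–C6'' aryne; the alkoxide of hemiketal A4 would add at C5'', the aryl anion at C6'' would attack the C8 ketone, and CH3I would cap the alkoxide to give A5, which has the constitution of 35.
- In favour: it is the most convergent plan, forms the dihydrofuran, the C8 stereocentre and the methyl ether in one pot, and lands one step from the target, so it beats the chosen plan on step economy. The cis ring fusion is automatic (equal to step 18), and the C7'' methoxy group should steer the alkoxide to C5''.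
- Against: the open-chain tautomer of A4 is an alkylidene cyclohexenetrione that can tautomerise irreversibly to a hydroxy-quinone. A hindered tertiary hemiketal alkoxide is a poor aryne trap. The aryl anion must reach a hindered ketone before it is protonated. The hexasubstituted A3 is long to make.
- Comparison: three irreversible anion-trapping events must occur in order, whereas the chosen key step is reversible and self-correcting.

Alternative 3: The cut removes C7–C8 and C4a–C8a. Forward, heating A6 would add the benzofuran 2,3-bond across the tethered 2-pyrone and expel CO2 to give the silyl dienol ether A7.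
- In favour: carbocycle, dihydropyran and both quaternary centres would form in one step with the cis relation fixed by the suprafacial addition. The C7 methoxy position is built into the pyrone (equal to step 17), and the C8 methoxy group is present from the start (better than the late methylation in step 18). Only oxidation to the C4=C4a enone and desilylation would follow, fewer steps than after 27.
- Against: both partners are electron-rich, so the cycloaddition is poorly matched and must also dearomatise the benzofuran. The C8a configuration relative to C2 would be set kinetically by the tether with no chance to equilibrate; on this point the chosen plan is better. The ketene-acetal-like 2-alkoxybenzofuran in A6 is acid-labile and hard to make from a secondary benzylic alcohol.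

Key step: step 14

Remark: direct C-acylation of 3,4,5-trimethoxyphenol would close the flavanone through the wrong oxygen (5,6,7-pattern), so its methyl ether 1 is used and taken as commercial. The (R)-ligand in step 3 is assigned by analogy with cyclic enones and would be exchanged for its antipode if the facial sense proved opposite. Compounds 11–18, 20 and 24 are mixtures of two epimers at the tetrahydropyranyl acetal carbon, which converge in step 14.

Notation: "Fl" = (2S,4R)-4-(tert-butyldimethylsilyloxy)-7,8-dimethoxy-2-phenyl-5-(tetrahydro-2H-pyran-2-yloxy)chroman-6-yl. Spiro compounds use the numbering of the target (upper unit O1–C8a, lower unit double-primed).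

## Route

Step 1
Reactants: 1 1,2,3,5-tetramethoxybenzene; 2 acetyl chloride
Product: 4 2'-hydroxy-3',4',6'-trimethoxyacetophenone, via 2',3',4',6'-tetramethoxyacetophenone 3 (not isolated)
Conditions: AlCl3 (2.5 equiv), Et2O, 0 °C → reflux; aq. HCl
Reagents that add atoms: none
Why: Friedel–Crafts acylation at one of the two equivalent free positions; AlCl3 then cleaves, through a six-membered chelate, the methyl ether squeezed between the acyl group and a methoxy neighbour, freeing the oxygen that becomes O1''.

Step 2
Reactants: 4 2'-hydroxy-3',4',6'-trimethoxyacetophenone; 5 N,N-dimethylformamide dimethyl acetal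
Product: 7 5,7,8-trimethoxy-4H-chromen-4-one, via enaminone 6 (not isolated)
Conditions: 5 (3 equiv), toluene, 100 °C; then conc. HCl, CH2Cl2, 40 °C
Reagents that add atoms: none
Why: Condensation to the enaminone, then acid-promoted addition–elimination by the phenol; this is the standard chromone synthesis from 2-hydroxyacetophenones.

Step 3
Reactants: 7 5,7,8-trimethoxy-4H-chromen-4-one; 8 phenylboronic acid
Product: 9 (2S)-5,7,8-trimethoxy-2-phenylchroman-4-one
Conditions: Pd(OCOCF3)2 (5 mol%), (R)-4-tert-butyl-2-(pyridin-2-yl)-4,5-dihydrooxazole (6 mol%), NH4PF6 (30 mol%), H2O (5 equiv), ClCH2CH2Cl, 60 °C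
Reagents that add atoms: none
Why: Asymmetric conjugate addition of an arylboronic acid to a chromone by a cationic divalent palladium catalyst; the pyridine-oxazoline ligand fixes the face of aryl insertion and so sets C2'' (S), and protonolysis releases the flavanone.

Step 4
Reactants: 9 (2S)-5,7,8-trimethoxy-2-phenylchroman-4-one
Product: 10 (2S)-5-hydroxy-7,8-dimethoxy-2-phenylchroman-4-one
Conditions: BCl3 (1.5 equiv), CH2Cl2, −78 → 0 °C; aq. NaHCO3
Reagents that add atoms: none
Why: Boron bridges the C4'' carbonyl and the peri 5''-methoxy oxygen, so only this ether is demethylated; the low temperature avoids ring opening and loss of the C2'' configuration.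

Step 5
Reactants: 10 (2S)-5-hydroxy-7,8-dimethoxy-2-phenylchroman-4-one
Product: 11 (2S)-7,8-dimethoxy-2-phenyl-5-(tetrahydro-2H-pyran-2-yloxy)chroman-4-one
Conditions: 3,4-dihydro-2H-pyran (5 equiv), PPTS (0.2 equiv), CH2Cl2, 40 °C
Reagents that add atoms: 3,4-dihydro-2H-pyran, C1=COCCC1
Why: Acid-catalysed acetal formation; the chelated phenol reacts slowly, hence the excess and gentle heating; the acetal later directs lithiation and is cleaved by the same weak acid as a triethylsilyl ether.

Step 6
Reactants: 11 (2S)-7,8-dimethoxy-2-phenyl-5-(tetrahydro-2H-pyran-2-yloxy)chroman-4-one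
Product: 12 (2S,4R)-7,8-dimethoxy-2-phenyl-5-(tetrahydro-2H-pyran-2-yloxy)chroman-4-ol
Conditions: LiBH(s-Bu)3 (L-Selectride, 1.5 equiv), THF, −78 °C; H2O
Reagents that add atoms: none
Why: Steric approach control: the bulky hydride should avoid the axial hydrogen on C2'' and attack equatorially, giving the pseudo-axial alcohol trans to the equatorial phenyl (4''R), which the peri substituent also favours.

Step 7
Reactants: 12 (2S,4R)-7,8-dimethoxy-2-phenyl-5-(tetrahydro-2H-pyran-2-yloxy)chroman-4-ol
Product: 13 (2S,4R)-4-(tert-butyldimethylsilyloxy)-7,8-dimethoxy-2-phenyl-5-(tetrahydro-2H-pyran-2-yloxy)chroman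
Conditions: TBSCl (2 equiv), imidazole (4 equiv), DMAP (cat.), DMF, 40 °C
Reagents that add atoms: tert-butyldimethylsilyl chloride, CC(C)(C)[Si](C)(C)Cl
Why: Silylation of a hindered secondary alcohol under basic conditions that leave the acetal intact.

Step 8
Reactants: 13 (2S,4R)-4-(tert-butyldimethylsilyloxy)-7,8-dimethoxy-2-phenyl-5-(tetrahydro-2H-pyran-2-yloxy)chroman; 14 3-methylbut-2-enoyl chloride
Product: 16 3-methyl-1-Fl-but-2-en-1-one, via aryllithium 15 (not isolated)
Conditions: n-BuLi (1.2 equiv), THF, 0 °C, 1 h; then cannulated into 14 (3 equiv), THF, −78 °C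
Reagents that add atoms: none
Why: Directed ortho-metalation at C6'', the only aryl C–H of that ring and flanked by the acetal oxygen and a methoxy group; inverse addition to excess acid chloride gives the ketone, which as a di-ortho-substituted aryl ketone resists a second addition.

Step 9
Reactants: 16 3-methyl-1-Fl-but-2-en-1-one
Product: 18 Fl-glyoxal (2-Fl-2-oxoacetaldehyde), via secondary ozonide 17 (not isolated)
Conditions: O3 (1.0 equiv, titrated solution in CH2Cl2), −78 °C; then Me2S, −78 °C → rt; azeotropic drying (toluene)
Reagents that add atoms: ozone, [O-][O+]=O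
Why: Ozonolysis of the trisubstituted enone alkene with one equivalent of ozone and reductive work-up; the conditions are neutral, so the acetal and the benzylic silyl ether survive.

Step 10
Reactants: 18 Fl-glyoxal; 19 ethyl diazoacetate
Product: 20 ethyl 4-Fl-3,4-dioxobutanoate
Conditions: SnCl2 (10 mol%), CH2Cl2, rt
Reagents that add atoms: none
Why: Roskamp reaction: the diazo carbon adds to the SnCl2-activated aldehyde and a 1,2-hydride shift with loss of N2 gives the β-keto ester (C8a–C4a bond); the electron-poor aroyl group should migrate less readily than hydride.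

Step 11
Reactants: 21 ethyl (S)-3-hydroxy-3-phenylpropanoate
Product: 22 ethyl (S)-3-phenyl-3-(triethylsilyloxy)propanoate
Conditions: Et3SiCl (1.2 equiv), imidazole (2 equiv), CH2Cl2, 0 °C → rt
Reagents that add atoms: chlorotriethylsilane, CC[Si](Cl)(CC)CC
Why: Standard silylation; the stereocentre that becomes C2 is untouched.

Step 12
Reactants: 22 ethyl (S)-3-phenyl-3-(triethylsilyloxy)propanoate
Product: 23 (S)-3-phenyl-3-(triethylsilyloxy)propanal
Conditions: i-Bu2AlH (1.1 equiv), CH2Cl2, −78 °C; MeOH, then aq. potassium sodium tartrate
Reagents that add atoms: none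
Why: Partial reduction through the aluminium hemiacetal, which is stable at −78 °C; the neutral work-up avoids β-elimination of the silyloxy group.

Step 13
Reactants: 20 ethyl 4-Fl-3,4-dioxobutanoate; 23 (S)-3-phenyl-3-(triethylsilyloxy)propanal
Product: 24 ethyl (5S)-2-(2-Fl-2-oxoacetyl)-5-phenyl-5-(triethylsilyloxy)pent-2-enoate (mixture of alkene isomers)
Conditions: piperidine (10 mol%), AcOH (10 mol%), 4 Å MS, CH2Cl2, 0 °C → rt
Reagents that add atoms: none
Why: Knoevenagel condensation at the strongly acidic methylene between the C8a ketone and the ester; low temperature and the buffered amine limit β-elimination from 23; the geometric mixture is acceptable because it converges in step 14.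

Step 14
Reactants: 24 ethyl (5S)-2-(2-Fl-2-oxoacetyl)-5-phenyl-5-(triethylsilyloxy)pent-2-enoate
Product: 27 spiroketal benzofuran-3-one ethyl ester (2S,8aS,2''S,4''R; C8 ketone; ester on C4a; 4''-OTBS), via dihydroxy diketone 25 (not isolated), via 2-hydroxybenzofuran-3-one hemiketal 26 (not isolated)
Conditions: PPTS (0.3 equiv), MeOH–CH2Cl2 (1:4), 0 °C → rt; then toluene, PPTS (cat.), 4 Å MS, 40 °C
Reagents that add atoms: none
Why: PPTS in methanol cleaves the aryl tetrahydropyranyl acetal and the secondary triethylsilyl ether to give 25 but is too weak to cleave the secondary tert-butyldimethylsilyl ether. The free C5'' phenol adds to the C8a carbonyl, the more electrophilic one because it sits between the C8 ketone and the alkylidene ester, in a 5-exo-trig closure to hemiketal 26. Acid ionises the hemiketal to a benzofuranone oxocarbenium ion, which the C2 hydroxyl captures in a 6-exo-trig closure; every event is reversible, so this is the classical acid-catalysed spiroketalization of a dihydroxy ketone under thermodynamic control. The new stereocentre C8a is controlled by C2 through the ring: phenyl pseudo-equatorial and the aryloxy oxygen axial (anomeric effect), which puts C8 cis to phenyl (8aS). C8a rather than C8 is the acceptor because only C8a can be reached through five- and six-membered rings. Ketalization should win over lactonization of the C2 hydroxyl onto the ester because hemiketal formation is fast and reversible at room temperature while acid-catalysed transesterification is slow. Both alkene isomers of 24 should converge because the oxocarbenium ion is delocalised towards C4 and methanol adds reversibly at C4. The C4'' silyl ether should survive because the acyl group on the arene damps ionisation at C4''.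

Step 15
Reactants: 27 spiroketal benzofuran-3-one ethyl ester
Product: 28 spiroketal benzofuran-3-one carboxylic acid (CO2H on C4a)
Conditions: LiOH·H2O (3 equiv), THF–MeOH–H2O (3:1:1), rt → 40 °C; 1 M HCl to pH 4
Reagents that add atoms: lithium hydroxide, [Li+].[OH-]
Why: Saponification; the C8 ketone has no α-hydrogen, and the ketal and silyl ether are base-stable; the acid may rest partly as the lactol formed with the neighbouring C8 carbonyl, which is reversible.

Step 16
Reactants: 28 spiroketal benzofuran-3-one carboxylic acid; 29 ethynyltrimethylsilane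
Product: 31 spiroketal benzofuran-3-one 3-(trimethylsilyl)propynoyl ketone (C5 ketone bearing C6≡C7–SiMe3), via acid chloride 30 (not isolated)
Conditions: 1-chloro-N,N,2-trimethylprop-1-en-1-amine (1.2 equiv), CH2Cl2, 0 °C → rt; then 29 (1.5 equiv), PdCl2(PPh3)2 (3 mol%), CuI (6 mol%), Et3N (2 equiv), THF, rt
Reagents that add atoms: none
Why: Neutral formation of the acid chloride, then Sonogashira-type acylation (zerovalent palladium inserts into the C–Cl bond, the copper acetylide transmetalates); no carbanion strong enough to attack the C8 ketone is present.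

Step 17
Reactants: 31 spiroketal benzofuran-3-one 3-(trimethylsilyl)propynoyl ketone
Product: 32 spiroketal benzofuran-3-one (E)-3-methoxyprop-2-enoyl ketone (C5 ketone bearing C6H=C7H–OMe)
Conditions: K2CO3 (0.1 equiv), MeOH, 0 °C → rt
Reagents that add atoms: methanol, CO
Why: Methoxide removes the C-silyl group and adds in conjugate fashion to the terminal ynone; the (E)-vinylogous ester is the thermodynamic isomer, and the methoxy group is thereby placed on C7 without ambiguity.

Step 18
Reactants: 32 spiroketal benzofuran-3-one (E)-3-methoxyprop-2-enoyl ketone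
Product: 35 4''-O-tert-butyldimethylsilyl ether of 6''-demethoxyneocalycopterone, via C7 vinyllithium 33 (not isolated), via C8 lithium alkoxide 34 (not isolated)
Conditions: lithium 2,2,6,6-tetramethylpiperidide (1.3 equiv), THF, −78 → −40 °C; then MeI (5 equiv), DMPU, −40 → 0 °C
Reagents that add atoms: iodomethane, CI
Why: Proposed new method: the vinylic C7–H of the (E)-3-methoxyenone lies cis to the C5 carbonyl, so the hindered amide should remove it with lithium held by the carbonyl oxygen (33); rotation about C5–C6 then brings C7 onto the screened face of the C8 ketone, where six-membered ring closure (34) can only give the cis fusion, C7 cis to C4a and the alkoxide cis to O1 (8S), and MeI caps the alkoxide; the closest known reaction type is the β-lithiation of (E)-3-methoxyacrylates by lithium amides and addition of the vinyllithium to ketones (tetronate synthesis), here applied to a ketone-type vinylogous ester and run intramolecularly.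

Step 19
Reactants: 35 4''-O-tert-butyldimethylsilyl ether of 6''-demethoxyneocalycopterone
Product: 36 6''-demethoxyneocalycopterone
Conditions: Bu4NF (1.5 equiv), AcOH (1.5 equiv), THF, 0 °C → rt
Reagents that add atoms: none
Why: Fluoride cleaves the Si–O bond; the acetic acid buffer protects the dienone and the vinylogous ester from base and avoids acid-promoted ionisation at C4''.

## Compound list

1 | 1,2,3,5-tetramethoxybenzene | COc1cc(OC)c(OC)c(OC)c1 | starting material
2 | acetyl chloride | CC(Cl)=O | starting material
3 | 2',3',4',6'-tetramethoxyacetophenone (not isolated) | CC(=O)c1c(OC)c(OC)c(OC)cc1OC | intermediate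
4 | 2'-hydroxy-3',4',6'-trimethoxyacetophenone | CC(=O)c1c(O)c(OC)c(OC)cc1OC | intermediate
5 | N,N-dimethylformamide dimethyl acetal | COC(OC)N(C)C | starting material
6 | (E)-3-(dimethylamino)-1-(2-hydroxy-3,4,6-trimethoxyphenyl)prop-2-en-1-one (not isolated) | CN(C)/C=C/C(=O)c1c(O)c(OC)c(OC)cc1OC | intermediate
7 | 5,7,8-trimethoxy-4H-chromen-4-one | O=c1ccoc2c(OC)c(OC)cc(OC)c12 | intermediate
8 | phenylboronic acid | OB(O)c1ccccc1 | starting material
9 | (2S)-5,7,8-trimethoxy-2-phenylchroman-4-one | COc1cc(OC)c(OC)c2O[C@H](c3ccccc3)CC(=O)c12 | intermediate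
10 | (2S)-5-hydroxy-7,8-dimethoxy-2-phenylchroman-4-one | Oc1cc(OC)c(OC)c2O[C@H](c3ccccc3)CC(=O)c12 | intermediate
11 | (2S)-7,8-dimethoxy-2-phenyl-5-(tetrahydro-2H-pyran-2-yloxy)chroman-4-one (acetal epimers) | c1c(OC2CCCCO2)c3c(c(OC)c1OC)O[C@H](c4ccccc4)CC3=O | intermediate
12 | (2S,4R)-7,8-dimethoxy-2-phenyl-5-(tetrahydro-2H-pyran-2-yloxy)chroman-4-ol | c1c(OC2CCCCO2)c3c(c(OC)c1OC)O[C@H](c4ccccc4)C[C@H]3O | intermediate
13 | (2S,4R)-4-(tert-butyldimethylsilyloxy)-7,8-dimethoxy-2-phenyl-5-(tetrahydro-2H-pyran-2-yloxy)chroman | c1c(OC2CCCCO2)c3c(c(OC)c1OC)O[C@H](c4ccccc4)C[C@H]3O[Si](C)(C)C(C)(C)C | intermediate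
14 | 3-methylbut-2-enoyl chloride | CC(C)=CC(Cl)=O | starting material
15 | 6-lithio derivative of 13, Fl–Li (not isolated) | [Li]c1c(OC2CCCCO2)c3c(c(OC)c1OC)O[C@H](c4ccccc4)C[C@H]3O[Si](C)(C)C(C)(C)C | intermediate
16 | 3-methyl-1-Fl-but-2-en-1-one | CC(C)=CC(=O)c1c(OC2CCCCO2)c3c(c(OC)c1OC)O[C@H](c4ccccc4)C[C@H]3O[Si](C)(C)C(C)(C)C | intermediate
17 | secondary ozonide of 16, 5,5-dimethyl-1,2,4-trioxolan-3-yl Fl ketone (not isolated) | CC1(C)OOC(O1)C(=O)c1c(OC2CCCCO2)c3c(c(OC)c1OC)O[C@H](c4ccccc4)C[C@H]3O[Si](C)(C)C(C)(C)C | intermediate
18 | Fl-glyoxal, 2-Fl-2-oxoacetaldehyde | O=CC(=O)c1c(OC2CCCCO2)c3c(c(OC)c1OC)O[C@H](c4ccccc4)C[C@H]3O[Si](C)(C)C(C)(C)C | intermediate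
19 | ethyl diazoacetate | CCOC(=O)C=[N+]=[N-] | starting material
20 | ethyl 4-Fl-3,4-dioxobutanoate | CCOC(=O)CC(=O)C(=O)c1c(OC2CCCCO2)c3c(c(OC)c1OC)O[C@H](c4ccccc4)C[C@H]3O[Si](C)(C)C(C)(C)C | intermediate
21 | ethyl (S)-3-hydroxy-3-phenylpropanoate | CCOC(=O)C[C@H](O)c1ccccc1 | starting material
22 | ethyl (S)-3-phenyl-3-(triethylsilyloxy)propanoate | CCOC(=O)C[C@H](O[Si](CC)(CC)CC)c1ccccc1 | intermediate
23 | (S)-3-phenyl-3-(triethylsilyloxy)propanal | O=CC[C@H](O[Si](CC)(CC)CC)c1ccccc1 | intermediate
24 | ethyl (5S)-2-(2-Fl-2-oxoacetyl)-5-phenyl-5-(triethylsilyloxy)pent-2-enoate, key-step precursor (alkene isomers; drawn with the chain cis to the diketone arm) | CCOC(=O)C(=C/C[C@H](O[Si](CC)(CC)CC)c1ccccc1)/C(=O)C(=O)c1c(OC2CCCCO2)c3c(c(OC)c1OC)O[C@H](c4ccccc4)C[C@H]3O[Si](C)(C)C(C)(C)C | intermediate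
25 | dihydroxy diketone, 24 without the triethylsilyl and tetrahydropyranyl groups (not isolated) | CCOC(=O)C(=C/C[C@H](O)c1ccccc1)/C(=O)C(=O)c1c(O)c3c(c(OC)c1OC)O[C@H](c4ccccc4)C[C@H]3O[Si](C)(C)C(C)(C)C | intermediate
26 | 2-hydroxybenzofuran-3-one hemiketal with the open hydroxy-alkenyl ester chain on C8a (not isolated) | CCOC(=O)C(=C/C[C@H](O)c1ccccc1)/C1(O)Oc2c3c(c(OC)c(OC)c2C1=O)O[C@H](c4ccccc4)C[C@H]3O[Si](C)(C)C(C)(C)C | intermediate
27 | spiroketal benzofuran-3-one ethyl ester (2S,8aS,2''S,4''R), key-step product | CCOC(=O)C1=CC[C@@H](c2ccccc2)O[C@]13Oc4c5c(c(OC)c(OC)c4C3=O)O[C@H](c6ccccc6)C[C@H]5O[Si](C)(C)C(C)(C)C | intermediate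
28 | spiroketal benzofuran-3-one carboxylic acid | OC(=O)C1=CC[C@@H](c2ccccc2)O[C@]13Oc4c5c(c(OC)c(OC)c4C3=O)O[C@H](c6ccccc6)C[C@H]5O[Si](C)(C)C(C)(C)C | intermediate
29 | ethynyltrimethylsilane | C#C[Si](C)(C)C | starting material
30 | spiroketal benzofuran-3-one acid chloride (not isolated) | ClC(=O)C1=CC[C@@H](c2ccccc2)O[C@]13Oc4c5c(c(OC)c(OC)c4C3=O)O[C@H](c6ccccc6)C[C@H]5O[Si](C)(C)C(C)(C)C | intermediate
31 | spiroketal benzofuran-3-one 3-(trimethylsilyl)propynoyl ketone | C[Si](C)(C)C#CC(=O)C1=CC[C@@H](c2ccccc2)O[C@]13Oc4c5c(c(OC)c(OC)c4C3=O)O[C@H](c6ccccc6)C[C@H]5O[Si](C)(C)C(C)(C)C | intermediate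
32 | spiroketal benzofuran-3-one (E)-3-methoxyprop-2-enoyl ketone | CO/C=C/C(=O)C1=CC[C@@H](c2ccccc2)O[C@]13Oc4c5c(c(OC)c(OC)c4C3=O)O[C@H](c6ccccc6)C[C@H]5O[Si](C)(C)C(C)(C)C | intermediate
33 | C7 vinyllithium of 32 (not isolated) | CO/C([Li])=C/C(=O)C1=CC[C@@H](c2ccccc2)O[C@]13Oc4c5c(c(OC)c(OC)c4C3=O)O[C@H](c6ccccc6)C[C@H]5O[Si](C)(C)C(C)(C)C | intermediate
34 | pentacyclic C8 lithium alkoxide (not isolated) | COC1=CC(=O)C2=CC[C@@H](c3ccccc3)O[C@]23Oc2c4c(c(OC)c(OC)c2[C@]13O[Li])O[C@H](c1ccccc1)C[C@H]4O[Si](C)(C)C(C)(C)C | intermediate
35 | 4''-O-tert-butyldimethylsilyl ether of 6''-demethoxyneocalycopterone | COC1=CC(=O)C2=CC[C@@H](c3ccccc3)O[C@]23Oc2c4c(c(OC)c(OC)c2[C@]13OC)O[C@H](c1ccccc1)C[C@H]4O[Si](C)(C)C(C)(C)C | intermediate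
36 | 6''-demethoxyneocalycopterone | COC1=CC(=O)C2=CC[C@@H](c3ccccc3)O[C@]23Oc2c4c(c(OC)c(OC)c2[C@]13OC)O[C@H](c1ccccc1)C[C@H]4O | target

## Step count and least certain steps

Total: 19 steps. Longest linear sequence: 17 steps (steps 1–10 and 13–19); steps 11–12 make the side chain.

Step 18 (labelled step). Removal of the C3 protons, which are vinylogous to the C5 ketone, could compete with vinylic metalation and lead to expulsion of O1 from C2 and ring opening; the amide could also add to the enone. The fallback uses known chemistry and sets out from 31. Sodium benzenesulfinate and AcOH in MeOH should give, by conjugate addition with loss of the silyl group, the (E)-2-(phenylsulfonyl)vinyl ketone F1. α-Metalation of vinyl sulfones and their addition to ketones is established, and the more acidic C7–H should be removed faster and at lower temperature; ring closure onto C8 and capping with MeI would give the cyclised C7 sulfone F2. NaOMe in MeOH at 0 °C would then exchange sulfinate for methoxide by addition–elimination at C7 and return to 35.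

Step 14 (key step). Acid-promoted ionisation at C4'' could cost the silyl ether (solvolysis to a methyl ether). Pyran closure could stall if the alkene geometry fails to equilibrate. The isomer with the chain cis to the ester could lactonize. The fallback separates the two closures and reverses their order, starting from 24: HF·pyridine buffered with pyridine (THF, 0 °C) removes only the triethylsilyl group, and the C2 hydroxyl adds to C8a to give the six-membered lactol F3, which is isolated. PPTS in MeOH–CH2Cl2, then toluene at 40 °C, removes the acetal, and the phenol displaces the anomeric hydroxyl to reach 27.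

Step 16. The neighbouring C8 carbonyl could trap the acyl chloride as a cyclic pseudo-chloride, and the acyl–palladium species could lose CO. The fallback starts from 28: EtSH, EDC·HCl and DMAP give the S-ethyl thioester F4, which cannot form a pseudo-halide. Palladium/copper-mediated coupling of the thioester with 29 (PdCl2(dppf), CuI, tri(2-furyl)phosphine, Et3N, DMF, 50 °C) would return to 31.

Step 13. The silyloxy group of 23 could be lost by β-elimination through its enamine, and a second molecule of 20 could add to the product. The fallback starts from 20 and 23 and avoids secondary amines: soft enolisation with MgBr2·OEt2 and Et3N (CH2Cl2, 0 °C) gives the aldol adduct F5, and dehydration with the inner salt of (methoxycarbonylsulfamoyl)triethylammonium hydroxide (toluene, 50 °C) returns to 24.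

Step 10. The aroyl group could migrate instead of hydride (giving a formyl keto ester), and the Lewis acid could cleave the acetal. The fallback starts from 18: DBU-catalysed addition of 19 (MeCN, 0 °C) gives the β-hydroxy-α-diazo ester F6, and Rh2(OAc)4 (1 mol%, CH2Cl2, rt) converts it to 20 by carbene formation and 1,2-hydride shift.

Step 6. Facial selectivity could be poor, with axial attack giving the 2'',4''-cis alcohol. The fallback starts from 11: NaBH4 (MeOH, 0 °C) gives the cis alcohol F7 by the well-established axial attack; Mitsunobu inversion (4-nitrobenzoic acid, PPh3, diisopropyl azodicarboxylate, THF, 0 °C) gives the trans 4-nitrobenzoate F8; K2CO3 in MeOH returns to 12.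

## Further compounds

F1 | step 18 | spiroketal benzofuran-3-one (E)-3-(phenylsulfonyl)prop-2-enoyl ketone | O=C(/C=C/S(=O)(=O)c1ccccc1)C1=CC[C@@H](c2ccccc2)O[C@]13Oc4c5c(c(OC)c(OC)c4C3=O)O[C@H](c6ccccc6)C[C@H]5O[Si](C)(C)C(C)(C)C
F2 | step 18 | 7-demethoxy-7-(phenylsulfonyl) analogue of 35 | O=S(=O)(c5ccccc5)C1=CC(=O)C2=CC[C@@H](c3ccccc3)O[C@]23Oc2c4c(c(OC)c(OC)c2[C@]13OC)O[C@H](c1ccccc1)C[C@H]4O[Si](C)(C)C(C)(C)C
F3 | step 14 | ethyl (6S)-2-hydroxy-2-(Fl-carbonyl)-6-phenyl-5,6-dihydro-2H-pyran-3-carboxylate (lactol) | CCOC(=O)C1=CC[C@@H](c2ccccc2)OC1(O)C(=O)c3c(OC5CCCCO5)c4c(c(OC)c3OC)O[C@H](c6ccccc6)C[C@H]4O[Si](C)(C)C(C)(C)C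
F4 | step 16 | spiroketal benzofuran-3-one S-ethyl thioester | CCSC(=O)C1=CC[C@@H](c2ccccc2)O[C@]13Oc4c5c(c(OC)c(OC)c4C3=O)O[C@H](c6ccccc6)C[C@H]5O[Si](C)(C)C(C)(C)C
F5 | step 13 | ethyl (5S)-2-(2-Fl-2-oxoacetyl)-3-hydroxy-5-phenyl-5-(triethylsilyloxy)pentanoate | CCOC(=O)C(C(O)C[C@H](O[Si](CC)(CC)CC)c1ccccc1)C(=O)C(=O)c2c(OC5CCCCO5)c3c(c(OC)c2OC)O[C@H](c4ccccc4)C[C@H]3O[Si](C)(C)C(C)(C)C
F6 | step 10 | ethyl 2-diazo-4-Fl-3-hydroxy-4-oxobutanoate | CCOC(=O)C(=[N+]=[N-])C(O)C(=O)c1c(OC2CCCCO2)c3c(c(OC)c1OC)O[C@H](c4ccccc4)C[C@H]3O[Si](C)(C)C(C)(C)C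
F7 | step 6 | (2S,4S)-7,8-dimethoxy-2-phenyl-5-(tetrahydro-2H-pyran-2-yloxy)chroman-4-ol | c1c(OC2CCCCO2)c3c(c(OC)c1OC)O[C@H](c4ccccc4)C[C@@H]3O
F8 | step 6 | (2S,4R)-7,8-dimethoxy-2-phenyl-5-(tetrahydro-2H-pyran-2-yloxy)chroman-4-yl 4-nitrobenzoate | c1c(OC2CCCCO2)c3c(c(OC)c1OC)O[C@H](c4ccccc4)C[C@H]3OC(=O)c5ccc(cc5)[N+](=O)[O-]
A1 | alternative 1 | biaryl bis-chromone | CC(C)(C)[Si](C)(C)Oc1c2c(c(OC)c(OC)c1-c3c(OC)cc(OCc4ccccc4)c5c3occc5=O)occc2=O
A2 | alternative 1 | (2S,2''S)-bis-flavanone | CC(C)(C)[Si](C)(C)Oc1c2c(c(OC)c(OC)c1-c3c(OC)cc(OCc4ccccc4)c5c3O[C@H](c6ccccc6)CC5=O)O[C@H](c7ccccc7)CC2=O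
A3 | alternative 2 | (2S,4R)-4-(tert-butyldimethylsilyloxy)-7,8-dimethoxy-2-phenyl-6-(trimethylsilyl)chroman-5-yl trifluoromethanesulfonate | C[Si](C)(C)c1c(OS(=O)(=O)C(F)(F)F)c2c(c(OC)c1OC)O[C@H](c3ccccc3)C[C@H]2O[Si](C)(C)C(C)(C)C
A4 | alternative 2 | (2S)-8a-hydroxy-7-methoxy-2-phenyl-2,3-dihydrochromene-5,8-dione (hemiketal) | COC1=CC(=O)C2=CC[C@@H](c3ccccc3)OC2(O)C1=O
A5 | alternative 2 | 4''-O-tert-butyldimethylsilyl ether of the target | COC1=CC(=O)C2=CC[C@@H](c3ccccc3)O[C@]23Oc2c4c(c(OC)c(OC)c2[C@]13OC)O[C@H](c1ccccc1)C[C@H]4O[Si](C)(C)C(C)(C)C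
A6 | alternative 3 | 2-alkoxy-3-methoxybenzofuran tethered through O1–C2–C3–C4 to C6 of a 3-methoxy-5-(triisopropylsilyloxy)-2-pyrone | COc1cc(O[Si](C(C)C)(C(C)C)C(C)C)c(CC[C@@H](c2ccccc2)Oc2oc3c4c(c(OC)c(OC)c3c2OC)O[C@H](c2ccccc2)C[C@H]4O[Si](C)(C)C(C)(C)C)oc1=O
A7 | alternative 3 | pentacyclic C5 triisopropylsilyl dienol ether | COC1=CC(O[Si](C(C)C)(C(C)C)C(C)C)=C2CC[C@@H](c3ccccc3)O[C@]23Oc2c4c(c(OC)c(OC)c2[C@]13OC)O[C@H](c1ccccc1)C[C@H]4O[Si](C)(C)C(C)(C)C
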